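Locants (skeletal atoms in the order of the target SMILES, methyl and hydroxyl groups unnumbered): C1 (=CH2), C2, C3 (Me), C4, C5, C6 (Me), C7 (OH), C8, C9, C10 (Me), C11–C13, C14 (Me), C15, C16 (ring-E C=O), O17, C18 (Me), C19 (OH), C20 (ketone); C21 is the ring-A lactone C=O. Rings: A (C6–C11, bridged by C21–O), B (C5, C6, C11–C14), C (C2–C5, C14, C15), D (C2, C3, C20, C19, C15), E (C15, C16, O17, C18, C19).
Enabling feature: ring D is an acyloin, the C20 ketone sitting next to the tertiary carbinol C19. C19 is also the fusion atom of lactone E, and C20 hangs from quaternary C3, held 1,3-diaxial to spiro C15 on ring C. Cutting C19–C20 gives a C3 aldehyde facing the ketone of a spiro furan-2,4-dione; they are rejoined by a carbene-catalysed intramolecular crossed benzoin in which the base-labile C18 epimers converge.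
Further cuts, in order: O17–C16 (lactonisation, ring E); C15–C19 (lactyl transfer from the C20 oxygen to a dienolate, which also sets C2=C1); C2–C1 (Negishi); C3–C20 (formaldehyde aldol); C10–C11, C6–C5 and C14–C15 together (cation–olefin tricyclisation giving rings A, B, C and the lactone bridge); C7–C8 (aldol); C4–C3 (dianion alkylation).
Forward: geranyl bromide + methyl 3-oxopentanoate → C7 enal → anti-aldol with a pent-4-ynoyl oxazolidinone → gold-made enol lactone → acid-triggered tricyclisation → C3 and C15 elaboration → ring E → ring D last.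
Stereochemistry: C7/C8 from the oxazolidinone auxiliary; C10, C11, C6, C5, C14 relayed from C8 through the bridged all-chair cascade of the two E-alkenes; C3 by axial attack; C15 by intramolecular delivery from the axial C3 arm; C18 from (R)-lactic acid and corrected dynamically; C19 by the forced cis fusion in the key step.

Key step: step 18

Remark 1: the MgCl2-catalysed anti-aldol (step 5) is assumed to follow the chelated-enolate model, so the (R)-benzyl auxiliary gives the (C7 R, C8 S) adduct; if the sense were opposite, the enantiomeric auxiliary would be used.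
Remark 2: C3 is an epimerisable, unassigned centre in 3–5 and 10–15 (SMILES left open there); 16, 17 and 21 are drawn as keto tautomers with the thermodynamically preferred equatorial groups.

Step 1
Reactants: 1 geranyl bromide; 2 methyl 3-oxopentanoate
Product: 3 methyl (6E)-4,7,11-trimethyl-3-oxododeca-6,10-dienoate
Conditions: NaH, THF, 0 °C; n-BuLi, 0 °C; then 1, 0 °C to rt; AcOH quench
Reagents that add atoms: none
Why: The β-keto ester dianion reacts at its more nucleophilic γ-carbon with the allylic bromide (SN2, dianion γ-alkylation), joining C4–C3 and placing the C3 methyl.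

Step 2
Reactants: 3 methyl (6E)-4,7,11-trimethyl-3-oxododeca-6,10-dienoate
Product: 4 methyl (6E,10E)-12-hydroxy-4,7,11-trimethyl-3-oxododeca-6,10-dienoate
Conditions: SeO2 (10 mol%), t-BuOOH (2.5 equiv), salicylic acid (10 mol%), CH2Cl2, rt
Reagents that add atoms: tert-butyl hydroperoxide, CC(C)(C)OO
Why: SeO2-catalysed allylic oxidation (ene reaction, then 2,3-sigmatropic shift) should attack the E-methyl of the terminal trisubstituted alkene selectively and give the E-allylic alcohol that becomes C7.

Step 3
Reactants: 4 methyl (6E,10E)-12-hydroxy-4,7,11-trimethyl-3-oxododeca-6,10-dienoate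
Product: 5 methyl (6E,10E)-4,7,11-trimethyl-3,12-dioxododeca-6,10-dienoate
Conditions: TEMPO (10 mol%), PhI(OAc)2 (1.1 equiv), CH2Cl2, rt
Reagents that add atoms: none
Why: Nitroxyl-catalysed oxidation is selective for the primary allylic alcohol and should leave the β-keto ester and both alkenes untouched, giving the E-enal.

Step 4
Reactants: 6 pent-4-ynoic acid; 7 (R)-4-benzyloxazolidin-2-one
Product: 9 (R)-4-benzyl-3-(pent-4-ynoyl)oxazolidin-2-one, via pent-4-ynoic pivalic anhydride 8 (not isolated)
Conditions: t-BuCOCl, Et3N, THF, −20 °C; then LiCl, 7, rt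
Reagents that add atoms: none
Why: N-Acylation of the oxazolidinone through the mixed pivalic anhydride is the standard mild acyl transfer and tolerates the terminal alkyne.

Step 5
Reactants: 9 (R)-4-benzyl-3-(pent-4-ynoyl)oxazolidin-2-one; 5 methyl (6E,10E)-4,7,11-trimethyl-3,12-dioxododeca-6,10-dienoate
Product: 11 anti-aldol imide (12R,13S; free 12-OH), via O-trimethylsilyl aldol adduct 10 (not isolated)
Conditions: MgCl2 (20 mol%), Et3N, Me3SiCl, EtOAc, rt; then CF3CO2H (cat.), MeOH
Reagents that add atoms: none
Why: The MgCl2-catalysed direct Evans anti-aldol of the chelated Z-enolate with the non-enolisable enal, with silyl trapping, should set C8 (S) and C7 (R) anti from the (R)-auxiliary, the β-keto ester being at most transiently silylated.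

Step 6
Reactants: 11 anti-aldol imide (12R,13S; free 12-OH)
Product: 12 12-O-tert-butyldimethylsilyl ether of 11
Conditions: t-BuMe2SiOTf, 2,6-lutidine, CH2Cl2, −78 to 0 °C
Reagents that add atoms: tert-butyldimethylsilyl trifluoromethanesulfonate, CC(C)(C)[Si](C)(C)OS(=O)(=O)C(F)(F)F
Why: Silyl triflate with a hindered pyridine base silylates the secondary allylic alcohol quickly at low temperature, and any enol silyl ether of the β-keto ester is hydrolysed on work-up.

Step 7
Reactants: 12 12-O-tert-butyldimethylsilyl ether of 11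
Product: 14 (2S,3R)-3-silyloxy-2-propargyl acid, via peroxy acid 13 (not isolated)
Conditions: LiOH, H2O2, THF/H2O, 0 °C; Na2SO3; then aq HCl to pH 3
Reagents that add atoms: hydrogen peroxide, OO
Why: Hydroperoxide attacks the exocyclic imide carbonyl selectively (standard auxiliary cleavage), sulfite reduces the peracid, and the methyl β-keto ester should survive as its enolate without epimerisation at C8.

Step 8
Reactants: 14 (2S,3R)-3-silyloxy-2-propargyl acid
Product: 15 γ-methylene butyrolactone (enol lactone) carrying the polyene β-keto ester chain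
Conditions: AuCl (5 mol%), K2CO3 (10 mol%), MeCN, rt
Reagents that add atoms: none
Why: Monovalent gold activates the terminal alkyne for anti 5-exo-dig attack of the carboxylate (cycloisomerisation of a 4-alkynoic acid), which leaves the alkenes, silyl ether and β-keto ester alone.

Step 9
Reactants: 15 γ-methylene butyrolactone (enol lactone) carrying the polyene β-keto ester chain
Product: 16 tricyclic lactone keto ester (rings A, B, C and the C21–O–C10 bridge closed; 7-OSiMe2t-Bu axial; 2-oxo; 15-CO2Me)
Conditions: HN(SO2CF3)2 (10 mol%), CH2Cl2, −78 to −40 °C, 5 mM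
Reagents that add atoms: none
Why: Proposed new method: C-protonation of the exocyclic enol-lactone carbon gives a cyclic acyloxycarbenium ion at C10 (the oxygen analogue of an N-acyliminium ion; closest known types are acetal- and N-acyliminium-initiated polyene cyclisations), which the C11=C6 alkene can reach only on the lactone face bearing the C7 chain, so C21 and the lactone oxygen become diaxial on a chair ring A, the anti C7/C8 relationship puts the silyloxy group axial, and anti-periplanar additions across the two E-alkenes with C-termination by the β-keto ester enol give trans-anti-trans rings B and C, the proton being returned on termination so that the acid is catalytic.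

Step 10
Reactants: 16 tricyclic lactone keto ester
Product: 17 3-(hydroxymethyl) derivative of 16 (C20 axial on C3)
Conditions: LiN(iPr)2 (2.2 equiv), THF, −78 to −20 °C; CH2O (gas, 1.1 equiv), −78 °C; AcOH quench
Reagents that add atoms: formaldehyde, C=O
Why: The β-keto ester dianion adds to formaldehyde at C3 (γ-aldol of a dianion) by axial attack on the ring-C face opposite the C14 methyl, which should set quaternary C3 with C20 axial and syn to the axial position of C15.

Step 11
Reactants: 18 (R)-lactic acid
Product: 20 (R)-2-[(tert-butyldimethylsilyl)oxy]propanoic acid, via bis-silylated lactic acid 19 (not isolated)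
Conditions: t-BuMe2SiCl (2.2 equiv), imidazole, DMF, rt; then THF/H2O, AcOH (cat.)
Reagents that add atoms: tert-butyldimethylsilyl chloride, CC(C)(C)[Si](C)(C)Cl
Why: Bis-silylation followed by selective hydrolysis of the labile silyl ester is a standard one-flask protection that does not touch the (R) centre.

Step 12
Reactants: 17 3-(hydroxymethyl) derivative of 16; 20 (R)-2-[(tert-butyldimethylsilyl)oxy]propanoic acid
Product: 21 C20 O-lactyl ester of 17
Conditions: DCC, DMAP (10 mol%), CH2Cl2, 0 °C to rt
Reagents that add atoms: none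
Why: Steglich esterification acylates the primary neopentyl alcohol under neutral conditions that avoid retro-aldol loss of formaldehyde.

Step 13
Reactants: 21 C20 O-lactyl ester of 17
Product: 22 enol triflate of 21 (C15=C2, 2-OSO2CF3)
Conditions: KN(SiMe3)2 (1.05 equiv), THF, −78 °C; PhN(SO2CF3)2, −78 to 0 °C; aq NH4Cl
Reagents that add atoms: N-phenylbis(trifluoromethanesulfonimide), O=S(=O)(N(c1ccccc1)S(=O)(=O)C(F)(F)F)C(F)(F)F
Why: One equivalent of base removes only the β-keto ester proton (C3 is now quaternary), and O-sulfonylation of that enolate gives the single possible enol triflate.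

Step 14
Reactants: 22 enol triflate of 21
Product: 23 allylsilane enoate (C15(CO2Me)=C2–CH2SiMe3)
Conditions: Me3SiCH2MgCl, ZnCl2, THF, 0 °C; then 22, Pd(OAc)2 (5 mol%), SPhos (10 mol%), 40 °C
Reagents that add atoms: (trimethylsilyl)methylmagnesium chloride, C[Si](C)(C)C[Mg]Cl
Why: Negishi coupling of the enol triflate with an sp3 organozinc lacking β-hydrogens installs C1 as a CH2SiMe3 group and should tolerate the esters and the lactone.

Step 15
Reactants: 23 allylsilane enoate
Product: 24 C15 lactyl ketone with C2=C1H2 and free 3-CH2OH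
Conditions: (Me2N)3S+ Me3SiF2− (1.2 equiv), THF, −78 to −20 °C; aq NH4Cl
Reagents that add atoms: none
Why: Proposed new method: fluoride attacks silicon of the γ-silyl enoate and unmasks the ester dienolate without strong base, its α-carbon C15 lies 1,3-diaxial to the C20–O–lactyl ester and attacks that ester carbonyl through a six-membered transition state (a Dieckmann-type O-to-C acyl transfer made irreversible by release of an alkoxide from a non-stabilised dienolate), which moves the double bond to C2=C1 and delivers C19 to C15 on the face of C20; the closest known types are fluoride-induced dienolate generation from 4-silylcrotonates and deconjugative α-acylation of ester dienolates.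

Step 16
Reactants: 24 C15 lactyl ketone with C2=C1H2 and free 3-CH2OH
Product: 25 C3 aldehyde (C20 = CHO) of 24
Conditions: Dess–Martin periodinane, CH2Cl2, rt
Reagents that add atoms: none
Why: Dess–Martin oxidation converts the only free hydroxyl (the C20 primary alcohol, drawn out of any hemiketal with the C19 ketone) into the α-quaternary, non-enolisable aldehyde.

Step 17
Reactants: 25 C3 aldehyde of 24
Product: 27 C3-formyl spiro furan-2,4-dione (ring E closed; 7-OH free), via desilylated hydroxy keto ester 26 (not isolated)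
Conditions: HF (48% aq), MeCN, 0 °C to rt; then TsOH·H2O (10 mol%), CH2Cl2, 4 Å sieves, 35 °C
Reagents that add atoms: none
Why: Aqueous HF removes both silyl ethers, and the freed C18 hydroxyl, held beside the C16 methyl ester on C15, lactonises by acid-catalysed 5-exo-trig transesterification, closing ring E before ring D.

Step 18
Reactants: 27 C3-formyl spiro furan-2,4-dione
Product: 28 Brasilianoid F
Conditions: 2-(pentafluorophenyl)-6,7-dihydro-5H-pyrrolo[2,1-c][1,2,4]triazolium tetrafluoroborate (20 mol%), Et3N (1.0 equiv), THF, 40 °C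
Reagents that add atoms: none
Why: The carbene adds to the non-enolisable C3 aldehyde and proton transfer gives the Breslow intermediate, an acyl-anion equivalent at C20, which attacks the C19 ketone of the spiro furan-2,4-dione and then releases the catalyst and the C19(OH)–C20(=O) acyloin. The closest known reaction type is the intramolecular crossed aldehyde–ketone benzoin cyclisation, including its dynamic variants on ketones with a labile α-stereocentre. Ring D closes in a 5-exo-trig mode; because C20 (on C3) and C19 (on C15) are both axial on the ring-C face opposite the C14 methyl, only the ketone face turned toward C2 is within reach, which fixes C19 with its hydroxyl on the convex face and makes rings D/E cis-fused and rings C/D a bicyclo[3.2.1]octane. C18 is α to the ketone and should equilibrate through the enol under the basic conditions, and attack anti to its methyl is favoured, so both C18 epimers should funnel to the natural one (methyl cis to the new hydroxyl), after which C18 can no longer epimerise. The step needs the aldehyde to act as donor and the ketone as acceptor, not an aldol of the C18 enolate onto the aldehyde; the quaternary aldehyde, the electrophilic β-dicarbonyl ketone and their enforced 1,3-diaxial proximity should secure this, and both lactone carbonyls are inert to the acyl-anion equivalent.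

Compound list
1 | geranyl bromide, (2E)-1-bromo-3,7-dimethylocta-2,6-diene | CC(C)=CCC/C(C)=C/CBr | starting material
2 | methyl 3-oxopentanoate | CCC(=O)CC(=O)OC | starting material
3 | methyl (6E)-4,7,11-trimethyl-3-oxododeca-6,10-dienoate (C4 racemic) | CC(C)=CCC/C(C)=C/CC(C)C(=O)CC(=O)OC | intermediate
4 | methyl (6E,10E)-12-hydroxy-4,7,11-trimethyl-3-oxododeca-6,10-dienoate | OC/C(C)=C/CC/C(C)=C/CC(C)C(=O)CC(=O)OC | intermediate
5 | methyl (6E,10E)-4,7,11-trimethyl-3,12-dioxododeca-6,10-dienoate | O=C/C(C)=C/CC/C(C)=C/CC(C)C(=O)CC(=O)OC | intermediate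
6 | pent-4-ynoic acid | C#CCCC(=O)O | starting material
7 | (R)-4-benzyloxazolidin-2-one | O=C1N[C@H](Cc2ccccc2)CO1 | starting material
8 | pent-4-ynoic pivalic anhydride | C#CCCC(=O)OC(=O)C(C)(C)C | intermediate
9 | (R)-4-benzyl-3-(pent-4-ynoyl)oxazolidin-2-one | C#CCCC(=O)N1[C@H](Cc2ccccc2)COC1=O | intermediate
10 | O-trimethylsilyl ether of aldol imide 11 | C#CC[C@H](C(=O)N1[C@H](Cc2ccccc2)COC1=O)[C@@H](O[Si](C)(C)C)/C(C)=C/CC/C(C)=C/CC(C)C(=O)CC(=O)OC | intermediate
11 | methyl (6E,10E,12R,13S)-13-[(R)-4-benzyl-2-oxooxazolidine-3-carbonyl]-12-hydroxy-4,7,11-trimethyl-3-oxohexadeca-6,10-dien-15-ynoate (anti-aldol imide) | C#CC[C@H](C(=O)N1[C@H](Cc2ccccc2)COC1=O)[C@@H](O)/C(C)=C/CC/C(C)=C/CC(C)C(=O)CC(=O)OC | intermediate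
12 | 12-O-tert-butyldimethylsilyl ether of 11 | C#CC[C@H](C(=O)N1[C@H](Cc2ccccc2)COC1=O)[C@@H](O[Si](C)(C)C(C)(C)C)/C(C)=C/CC/C(C)=C/CC(C)C(=O)CC(=O)OC | intermediate
13 | peroxy acid corresponding to 14 | C#CC[C@H](C(=O)OO)[C@@H](O[Si](C)(C)C(C)(C)C)/C(C)=C/CC/C(C)=C/CC(C)C(=O)CC(=O)OC | intermediate
14 | (2S,3R,4E,8E)-3-[(tert-butyldimethylsilyl)oxy]-14-methoxy-4,8,11-trimethyl-12,14-dioxo-2-(prop-2-yn-1-yl)tetradeca-4,8-dienoic acid | C#CC[C@H](C(=O)O)[C@@H](O[Si](C)(C)C(C)(C)C)/C(C)=C/CC/C(C)=C/CC(C)C(=O)CC(=O)OC | intermediate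
15 | methyl (6E,10E,12R)-12-[(tert-butyldimethylsilyl)oxy]-4,7,11-trimethyl-12-[(3S)-5-methylidene-2-oxooxolan-3-yl]-3-oxododeca-6,10-dienoate (enol lactone) | C=C1C[C@H](C(=O)O1)[C@@H](O[Si](C)(C)C(C)(C)C)/C(C)=C/CC/C(C)=C/CC(C)C(=O)CC(=O)OC | intermediate
16 | tricyclic lactone keto ester: rings A, B, C trans-anti-trans; C21(=O)–O–C10 bridge on the face of the C6 methyl; 7-OSiMe2t-Bu axial (anti to C6-Me); 2-oxo; 15-CO2Me and 3-Me equatorial | O=C1[C@@H](C)C[C@H]3[C@]4(C)[C@H](O[Si](C)(C)C(C)(C)C)[C@@H]5C[C@@](C)(OC5=O)[C@H]4CC[C@]3(C)[C@H]1C(=O)OC | intermediate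
17 | 3-(hydroxymethyl) derivative of 16, C20 axial on C3 on the face opposite the C14 methyl | O=C1[C@@](CO)(C)C[C@H]3[C@]4(C)[C@H](O[Si](C)(C)C(C)(C)C)[C@@H]5C[C@@](C)(OC5=O)[C@H]4CC[C@]3(C)[C@H]1C(=O)OC | intermediate
18 | (R)-lactic acid | C[C@@H](O)C(=O)O | starting material
19 | tert-butyldimethylsilyl (R)-2-[(tert-butyldimethylsilyl)oxy]propanoate | C[C@@H](O[Si](C)(C)C(C)(C)C)C(=O)O[Si](C)(C)C(C)(C)C | intermediate
20 | (R)-2-[(tert-butyldimethylsilyl)oxy]propanoic acid | C[C@@H](O[Si](C)(C)C(C)(C)C)C(=O)O | intermediate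
21 | C20 O-[(R)-2-(tert-butyldimethylsilyloxy)propanoyl] ester of 17 | O=C1[C@@](COC(=O)[C@@H](C)O[Si](C)(C)C(C)(C)C)(C)C[C@H]3[C@]4(C)[C@H](O[Si](C)(C)C(C)(C)C)[C@@H]5C[C@@](C)(OC5=O)[C@H]4CC[C@]3(C)[C@H]1C(=O)OC | intermediate
22 | enol triflate of 21 (C15=C2, 2-OSO2CF3) | FC(F)(F)S(=O)(=O)OC=1[C@@](COC(=O)[C@@H](C)O[Si](C)(C)C(C)(C)C)(C)C[C@H]3[C@]4(C)[C@H](O[Si](C)(C)C(C)(C)C)[C@@H]5C[C@@](C)(OC5=O)[C@H]4CC[C@]3(C)C=1C(=O)OC | intermediate
23 | allylsilane enoate: C15(CO2Me)=C2–CH2SiMe3, C3 arm as in 21 | C[Si](C)(C)CC=1[C@@](COC(=O)[C@@H](C)O[Si](C)(C)C(C)(C)C)(C)C[C@H]3[C@]4(C)[C@H](O[Si](C)(C)C(C)(C)C)[C@@H]5C[C@@](C)(OC5=O)[C@H]4CC[C@]3(C)C=1C(=O)OC | intermediate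
24 | C15 lactyl ketone: 15-CO2Me equatorial, 15-C(=O)CH(CH3)OSiMe2t-Bu axial (C18 R), C2=C1H2, 3-CH2OH (may sit as the C20–O–C19 hemiketal) | C=C1[C@@](CO)(C)C[C@H]3[C@]4(C)[C@H](O[Si](C)(C)C(C)(C)C)[C@@H]5C[C@@](C)(OC5=O)[C@H]4CC[C@]3(C)[C@@]1(C(=O)[C@@H](C)O[Si](C)(C)C(C)(C)C)C(=O)OC | intermediate
25 | C3 aldehyde (C20 = CHO) of 24 | C=C1[C@@](C=O)(C)C[C@H]3[C@]4(C)[C@H](O[Si](C)(C)C(C)(C)C)[C@@H]5C[C@@](C)(OC5=O)[C@H]4CC[C@]3(C)[C@@]1(C(=O)[C@@H](C)O[Si](C)(C)C(C)(C)C)C(=O)OC | intermediate
26 | bis-desilylated hydroxy keto ester (7-OH, 18-OH) | C=C1[C@@](C=O)(C)C[C@H]3[C@]4(C)[C@H](O)[C@@H]5C[C@@](C)(OC5=O)[C@H]4CC[C@]3(C)[C@@]1(C(=O)[C@@H](C)O)C(=O)OC | intermediate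
27 | seco-aldehyde: spiro furan-2,4-dione at C15 (ring E closed, C19 ketone axial), 3-CHO axial, 7-OH, C2=C1H2 | C=C1[C@@](C=O)(C)C[C@H]3[C@]4(C)[C@H](O)[C@@H]5C[C@@](C)(OC5=O)[C@H]4CC[C@]3(C)[C@@]13C(=O)O[C@H](C)C3=O | intermediate
28 | Brasilianoid F | C=C1[C@@]2(C)C[C@H]3[C@]4(C)[C@H](O)[C@@H]5C[C@@](C)(OC5=O)[C@H]4CC[C@]3(C)[C@@]13C(=O)O[C@H](C)[C@@]3(O)C2=O | target

Total step count: 18. Longest linear sequence: 16 steps (1–3, 5–10, 12–18).

Steps most likely to fail:

1. Step 9 (proposed new method). The allylic silyl ether may ionise, its oxygen may capture the acyloxycarbenium ion, ring A may close through the wrong alkene face, or the cascade may end by O-termination at the β-keto ester. Fallback with known chemistry, from 5 and 9 back to 16: a Bu2BOTf/iPr2NEt syn-aldol of 9 with 5 should give syn-aldol imide F1; silylation of F1 with t-BuMe2SiOTf and 2,6-lutidine gives silyl ether F2; MeOMgBr exchanges the auxiliary of F2 for methoxide and gives methyl ester F3. An alkyne-initiated polyene cyclisation of F3 with a cationic monovalent gold catalyst (Ph3PAuCl/AgSbF6) or InBr3 (6-exo-dig; A(1,2) strain keeps the silyloxy group axial and the ester equatorial) should give tricyclic exo-methylene ester F4. Deprotonation of F4 with LiN(iPr)2 and kinetic protonation should give axial C8 ester F5, and CF3SO3H-catalysed lactonisation of F5 onto the exocyclic alkene rejoins the route at 16.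

2. Step 15 (proposed new method). The dienolate may be protonated, may react through its γ-carbon, or a silyl ether may be lost before acyl transfer. Fallback with known chemistry, from 22 back to 24: Negishi methylation of 22 (MeZnCl, Pd(OAc)2/SPhos) gives β-methyl enoate F6; kinetic γ-deprotonation of F6 at the methyl group cis to the ester with lithium 2,2,6,6-tetramethylpiperidide at −78 °C (deconjugative α-acylation of an ester dienolate) should give the same dienolate and hence 24.

3. Step 18 (key step). The C18 enolate may add to the aldehyde in an aldol reaction, or the hindered aldehyde may fail to form the acyl-anion equivalent. Fallback, from 27 to 28: SmI2-mediated ketyl cyclisation of the aldehyde onto the ketone (pinacol-type coupling, THF, −78 °C; the ring-E C18–O17 bond lies near the plane of the C19 carbonyl and is poorly aligned for reductive cleavage) should give cis-C19,C20-diol F7; selective oxidation of the secondary C20 hydroxyl of F7 through the stannylene acetal (Bu2SnO, then N-bromosuccinimide) gives 28.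

Further compounds
F1 | step 9 | syn-aldol imide (12R,13R), C8 epimer of 11 | C#CC[C@@H](C(=O)N1[C@H](Cc2ccccc2)COC1=O)[C@@H](O)/C(C)=C/CC/C(C)=C/CC(C)C(=O)CC(=O)OC
F2 | step 9 | 12-O-tert-butyldimethylsilyl ether of F1 | C#CC[C@@H](C(=O)N1[C@H](Cc2ccccc2)COC1=O)[C@@H](O[Si](C)(C)C(C)(C)C)/C(C)=C/CC/C(C)=C/CC(C)C(=O)CC(=O)OC
F3 | step 9 | methyl ester from F2 (auxiliary exchanged for OMe) | C#CC[C@@H](C(=O)OC)[C@@H](O[Si](C)(C)C(C)(C)C)/C(C)=C/CC/C(C)=C/CC(C)C(=O)CC(=O)OC
F4 | step 9 | tricyclic exo-methylene ester: C10=CH2, 8-CO2Me equatorial, 7-OSiMe2t-Bu axial, ring C β-keto ester | O=C1[C@@H](C)C[C@H]3[C@]4(C)[C@H](O[Si](C)(C)C(C)(C)C)[C@H](C(=O)OC)CC(=C)[C@H]4CC[C@]3(C)[C@H]1C(=O)OC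
F5 | step 9 | C8 epimer of F4 (8-CO2Me axial) | O=C1[C@@H](C)C[C@H]3[C@]4(C)[C@H](O[Si](C)(C)C(C)(C)C)[C@@H](C(=O)OC)CC(=C)[C@H]4CC[C@]3(C)[C@H]1C(=O)OC
F6 | step 15 | β-methyl enoate: C15(CO2Me)=C2–CH3, C3 arm as in 21 | CC=1[C@@](COC(=O)[C@@H](C)O[Si](C)(C)C(C)(C)C)(C)C[C@H]3[C@]4(C)[C@H](O[Si](C)(C)C(C)(C)C)[C@@H]5C[C@@](C)(OC5=O)[C@H]4CC[C@]3(C)C=1C(=O)OC
F7 | step 18 | cis-C19,C20-diol (20-deoxo-20-hydroxy Brasilianoid F) | C=C1[C@@]2(C)C[C@H]3[C@]4(C)[C@H](O)[C@@H]5C[C@@](C)(OC5=O)[C@H]4CC[C@]3(C)[C@@]13C(=O)O[C@H](C)[C@@]3(O)[C@@H]2O
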